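The target is cut at the C4–O–C4′ ether bridge and at the C4–C4a bond of each pyran (C) ring. This exploits one feature: both flavan units have the same (2S,4R) centres and the same A ring, apart from one methyl group on O5. Both therefore come from a single (S)-3-aryloxy-3-phenylpropanal whose 3,4,5-trimethoxyphenoxy ring offers two equivalent ortho carbons. One acid-catalysed, dehydrating operation joins two aldehyde molecules into the C2-symmetric hexamethyl ether. It closes both rings, forms two C–C bonds and one C–O bond, and sets both C4 centres by relay from C2. Acid-free nucleophilic removal of one 5-O-methyl group finishes the synthesis.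

Key step: step 4

Remarks on the chemistry:
- Flavan numbering is used: O1, C2 bearing phenyl, C3, C4, C4a, C5–C8, C8a, with primes for the second unit.
- The target SMILES reads 2S,4R in both units, so phenyl and bridging oxygen are trans on each pyran ring.
- The aldehyde keeps three methoxy groups on purpose. Any other group on the later O5 would make the two ortho carbons of the aryloxy ring different and turn the ring closure into a regiochemical problem.
- The O5 methyl group is therefore removed last, with a nucleophile and not with BCl3 or MgI2. Those reagents would ionise the doubly benzylic bridge and, without a C4 carbonyl group, have no bias for O5.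
- Assumption: lithium diphenylphosphide is bought as its THF solution.

Step 1
Reactants: 1 3,4,5-trimethoxyphenol; 2 (R)-3-chloro-1-phenylpropan-1-ol
Product: 3 (S)-5-(3-chloro-1-phenylpropoxy)-1,2,3-trimethoxybenzene
Conditions: PPh3 (1.2 equiv), DIAD (1.2 equiv), THF, 0 °C → rt
Reagents that add atoms: none
Why: Mitsunobu etherification, in which the phenoxide displaces the phosphonium-activated benzylic hydroxyl group by SN2 with inversion, so that the bought (R) centre becomes the (S) centre that ends as C2 and C2′, while the primary chloride is inert.

Step 2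
Reactants: 3 (S)-5-(3-chloro-1-phenylpropoxy)-1,2,3-trimethoxybenzene
Product: 5 (S)-3-phenyl-3-(3,4,5-trimethoxyphenoxy)propan-1-ol, via acetate 4 (not isolated)
Conditions: KOAc (2 equiv), DMF, 90 °C; then MeOH, K2CO3 (0.2 equiv), rt
Reagents that add atoms: potassium acetate, CC(=O)[O-].[K+] (one of its oxygen atoms stays as the hydroxyl oxygen of 5)
Why: SN2 displacement of the primary chloride by acetate followed in the same flask by base-catalysed transesterification with methanol, neither of which touches the benzylic aryl ether centre, which has no acidifying neighbour at this oxidation level.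

Step 3
Reactants: 5 (S)-3-phenyl-3-(3,4,5-trimethoxyphenoxy)propan-1-ol
Product: 6 (S)-3-phenyl-3-(3,4,5-trimethoxyphenoxy)propanal
Conditions: Dess–Martin periodinane (1.1 equiv), CH2Cl2, 0 °C → rt; dilute with Et2O–hexane, filter through Celite and a short silica pad, use at once
Reagents that add atoms: none
Why: Dess–Martin oxidation stops at the aldehyde under non-aqueous, weakly acidic conditions, so the β-aryloxy aldehyde never meets a base that could expel the aryloxide (E1cB), and the stereocentre is untouched.

Step 4
Reactants: 6 (S)-3-phenyl-3-(3,4,5-trimethoxyphenoxy)propanal (two molecules)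
Product: 9 bis[(2S,4R)-5,6,7-trimethoxy-2-phenylchroman-4-yl] ether (C2-symmetric hexamethyl ether), via flavan-4-ol 7 (not isolated), via oxocarbenium ion 8 (not isolated)
Conditions: Sc(OTf)3 (5 mol %), powdered 4 Å MS, CH2Cl2 (0.5 M), −40 → 0 °C; Et3N quench
Reagents that add atoms: none
Why: Proposed new method: Sc(III) activates the aldehyde of one molecule of 6 for attack by its own arene carbon ortho to the aryl ether oxygen, which gives flavan-4-ol 7 (first C4–C4a bond, first pyran ring); O4 of 7 adds to a second molecule of 6, loss of water to the sieves gives oxocarbenium ion 8, and 8 is closed by its own arene (C4–O bond, second C4–C4a bond, second pyran ring), while any 7 that finds no aldehyde left can reach the same ether by ionisation at C4 and capture by a second molecule of 7. The closest known reaction types are the intramolecular Friedel–Crafts hydroxyalkylation of 3-aryloxypropanals to chroman-4-ols, the Lewis acid cyclisation of 3-aryloxypropanal acetals to 4-alkoxychromans, the reductive and allylative (Sakurai-type) homo-etherification of aldehydes and the dehydrative self-etherification of electron-rich benzylic alcohols; new is that one aldehyde plays all roles in one flask, with an arene ending both halves. Both rings close in the 6-exo-trig mode with respect to the C=O or C=O+ bond (the arene C=C bond lies inside the new ring) through a chair-like array with the phenyl group on C2 equatorial. C4 and C4′ are each controlled by the C2 centre of their own half: the ortho-methoxy group next to the attacking carbon (later 5-OMe) pushes the oxygen substituent of the reacting carbon into the pseudoaxial position, trans to the equatorial phenyl group (4R), and a cis C4–O bond can re-ionise to the cation stabilised by O1, 5-OMe and 7-OMe and be recaptured from the pseudoaxial side. Regioselectivity is secured by the substrate, since the two ortho carbons of the 3,4,5-trimethoxyphenoxy ring are equivalent, and exchange of partners is harmless, since both halves are identical. What the step must win is capture of C4 by oxygen instead of by C8 of another flavan unit or loss of H3 to the flav-3-ene; here the substrate helps because C8 sits between O1 and a 7-OMe group whose methyl is turned towards it by the 6-OMe group, and a weak catalyst, low temperature, high concentration and an early amine quench do the rest.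

Step 5
Reactants: 9 bis[(2S,4R)-5,6,7-trimethoxy-2-phenylchroman-4-yl] ether
Product: 10 beilschmieflavonoid B, (2S,4R)-6,7-dimethoxy-2-phenyl-4-{[(2S,4R)-5,6,7-trimethoxy-2-phenylchroman-4-yl]oxy}chroman-5-ol
Conditions: LiPPh2 (1.0 equiv, 0.5 M in THF), THF, 0 °C → rt; sat. aq NH4Cl
Reagents that add atoms: none
Why: Nucleophilic aryl methyl ether cleavage with lithium diphenylphosphide (SN2 at CH3) runs at room temperature without acid, conditions that acetal-like C–O bonds such as the doubly benzylic bridge tolerate; it should pick a 5-OMe group because this is the only methoxy group that is both twisted out of conjugation (between C4a and 6-OMe) and meta to two ring oxygens (best phenoxide leaving group, Li+ held by O4, O5 and O6), while C2 symmetry makes both 5-OMe groups equivalent, one equivalent of reagent limits the reaction to one of them, and no stereocentre is involved.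

Compound list
1 | 3,4,5-trimethoxyphenol | COc1cc(O)cc(OC)c1OC | starting material
2 | (R)-3-chloro-1-phenylpropan-1-ol | ClCC[C@H](c1ccccc1)O | starting material
3 | (S)-5-(3-chloro-1-phenylpropoxy)-1,2,3-trimethoxybenzene | ClCC[C@@H](c1ccccc1)Oc1cc(OC)c(OC)c(OC)c1 | intermediate
4 | (S)-3-phenyl-3-(3,4,5-trimethoxyphenoxy)propyl acetate (not isolated) | CC(=O)OCC[C@@H](c1ccccc1)Oc1cc(OC)c(OC)c(OC)c1 | intermediate
5 | (S)-3-phenyl-3-(3,4,5-trimethoxyphenoxy)propan-1-ol | OCC[C@@H](c1ccccc1)Oc1cc(OC)c(OC)c(OC)c1 | intermediate
6 | (S)-3-phenyl-3-(3,4,5-trimethoxyphenoxy)propanal | O=CC[C@@H](c1ccccc1)Oc1cc(OC)c(OC)c(OC)c1 | intermediate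
7 | (2S,4R)-5,6,7-trimethoxyflavan-4-ol, 2,4-trans (not isolated) | O[C@@H]1C[C@@H](c2ccccc2)Oc2cc(OC)c(OC)c(OC)c21 | intermediate
8 | oxocarbenium ion from O4 of 7 and the aldehyde carbon of 6, cation shown (not isolated) | COc1cc2c(c(OC)c1OC)[C@H]([O+]=CC[C@@H](c1ccccc1)Oc1cc(OC)c(OC)c(OC)c1)C[C@@H](c1ccccc1)O2 | intermediate
9 | bis[(2S,4R)-5,6,7-trimethoxy-2-phenylchroman-4-yl] ether (5-O-methylbeilschmieflavonoid B) | COc1cc2c(c(OC)c1OC)[C@H](O[C@@H]1C[C@@H](c3ccccc3)Oc3cc(OC)c(OC)c(OC)c31)C[C@@H](c1ccccc1)O2 | intermediate
10 | beilschmieflavonoid B | COc1cc2c(c(O)c1OC)[C@H](O[C@@H]1C[C@@H](c3ccccc3)Oc3cc(OC)c(OC)c(OC)c31)C[C@@H](c1ccccc1)O2 | target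

Total step count: 5. Longest linear sequence: 5 steps (from 1 and 2 to 10).

Steps most likely to fail

Step 4 (bears the label).
- Risk: the C4 cation may be captured by carbon instead of oxygen (C4 to C8 oligomerisation). A proton may be lost from C3. The acid may expel the aryloxy group from the aldehyde before ring closure.
- Fallback, known chemistry only, from 5 back to 9: oxidation of 5 with TEMPO/PhI(OAc)2 in MeCN–H2O gives (S)-3-phenyl-3-(3,4,5-trimethoxyphenoxy)propanoic acid F1. Intramolecular Friedel–Crafts acylation (TFAA, CH2Cl2, 0 °C) gives (S)-5,6,7-trimethoxyflavanone F2. NaBH4 (MeOH–THF, 0 °C) gives the 2,4-cis alcohol (2S,4S)-5,6,7-trimethoxyflavan-4-ol F3. Catalytic camphorsulfonic acid over 4 Å sieves in CH2Cl2 then epimerises it through the C4 cation to 7 and condenses 7 to 9, by the dehydrative self-etherification known for electron-rich benzylic alcohols. The C–C bonds are thus made by acylation, which cannot over-alkylate, and only the ether bond is left to cation chemistry.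

Step 5.
- Risk: a wrong methoxy group (6- or 7-OMe) may be cleaved, or both 5-OMe groups.
- Fallback from 9 to 10: mild hydrolysis of 9 (PPTS, THF–H2O, rt) returns two molecules of 7, now isolated. Part of it is oxidised (MnO2, CH2Cl2) to the flavanone F2. Its C4 carbonyl group chelates BCl3 and directs cleavage to the peri 5-OMe group only (CH2Cl2, −78 → 0 °C), giving (S)-5-hydroxy-6,7-dimethoxyflavanone F4. NaBH4 gives (2S,4S)-5-hydroxy-6,7-dimethoxyflavan-4-ol F5. Gentle warming in toluene over sieves removes water and gives the ortho-quinone methide F6. An excess of 7 adds through O4 to C4 of this species from the pseudoaxial side (oxa-Michael addition) and gives 10 without acid, so the partners cannot scramble.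

Step 3.
- Risk: β-elimination of the aryloxide, or premature ring closure, during oxidation and isolation.
- Fallback from 1 to 6: Mitsunobu coupling of 1 with purchased (R)-1-phenylbut-3-en-1-ol gives (S)-1,2,3-trimethoxy-5-[(1-phenylbut-3-en-1-yl)oxy]benzene F7. OsO4 (cat.)/NMO in acetone–H2O gives (4S)-4-phenyl-4-(3,4,5-trimethoxyphenoxy)butane-1,2-diol F8 as an epimer mixture at the new carbinol. NaIO4 on silica gel in CH2Cl2 cleaves the glycol under neutral heterogeneous conditions. Filtration delivers a solution of 6 that goes directly into step 4.

Further compounds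
F1 | step 4 | (S)-3-phenyl-3-(3,4,5-trimethoxyphenoxy)propanoic acid | OC(=O)C[C@@H](c1ccccc1)Oc1cc(OC)c(OC)c(OC)c1
F2 | step 4 | (S)-5,6,7-trimethoxyflavanone | O=C1C[C@@H](c2ccccc2)Oc2cc(OC)c(OC)c(OC)c21
F3 | step 4 | (2S,4S)-5,6,7-trimethoxyflavan-4-ol (2,4-cis) | O[C@H]1C[C@@H](c2ccccc2)Oc2cc(OC)c(OC)c(OC)c21
F4 | step 5 | (S)-5-hydroxy-6,7-dimethoxyflavanone | O=C1C[C@@H](c2ccccc2)Oc2cc(OC)c(OC)c(O)c21
F5 | step 5 | (2S,4S)-5-hydroxy-6,7-dimethoxyflavan-4-ol (2,4-cis) | O[C@H]1C[C@@H](c2ccccc2)Oc2cc(OC)c(OC)c(O)c21
F6 | step 5 | (S)-6,7-dimethoxy-2-phenyl-2,3-dihydrochromen-5-one, the ortho-quinone methide (C4=C4a, C5=O) | O=C1C(OC)=C(OC)C=C2O[C@H](c3ccccc3)CC=C12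
F7 | step 3 | (S)-1,2,3-trimethoxy-5-[(1-phenylbut-3-en-1-yl)oxy]benzene | C=CC[C@@H](c1ccccc1)Oc1cc(OC)c(OC)c(OC)c1
F8 | step 3 | (4S)-4-phenyl-4-(3,4,5-trimethoxyphenoxy)butane-1,2-diol (epimers at C2) | OCC(O)C[C@@H](c1ccccc1)Oc1cc(OC)c(OC)c(OC)c1
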